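| flask | starting complex | incoming ligand | protic impurity | remark | time |
|---|---|---|---|---|---|
| east | 0.010 M | 0.0093 M | 2 mM | run made earlier |  |
| north-west | 0.010 M | 0.020 M | 2 mM | run made earlier |  |
| west | 0.010 M | 0.036 M | 2 mM | run made earlier |  |
| gamma | 0.010 M | 0.0400 M | 2.00 mM |  | 20 h |
| theta | 0.010 M | 0.0100 M | 2.00 mM |  | 20 h |

| run | time / h | complex with three exchanged / % |
|---|---|---|
| east | 0.833 | 0 |
| east | 2.50 | 2 |
| east | 5.00 | 0 |
| east | 8.00 | 0 |
| east | 10.0 | 6 |
| north-west | 2.00 | 2 |
| north-west | 4.00 | 5 |
| north-west | 6.00 | 6 |
| north-west | 8.00 | 15 |
| north-west | 10.0 | 10 |
| west | 0.833 | 1 |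
| west | 2.50 | 8 |
| west | 5.00 | 17 |
| west | 8.00 | 29 |
| west | 10.0 | 38 |

(readings scatter by 2 percentage points)



1. which of these holds the largest part of the starting complex at the end of gamma (complex with three exchanged / complex with two exchanged / complex with one exchanged / starting complex)
2. which of these holds the largest part of the starting complex at the end of theta (complex with three exchanged / complex with two exchanged / complex with one exchanged / starting complex)
3. amount of complex with three exchanged at the end of gamma, in percent of the starting complex charged

**Time first.** Time was my first doubt. The west run stood at 38% after 10.0 h and rose nearly in a straight line. Gamma runs for 20 h, so doubling that reading gave 76.0%.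

**Counting turnovers.** I distrusted the line, so I counted. Each exchange costs one incoming ligand, and I assumed the protic impurity destroys its own amount of ligand. Gamma's usable ligand per starting complex charged is 3.80; I call this the turnover budget. Full exchange costs 3 turnovers, so gamma can pay. But paying slows the flask. At that doubled reading, 1.52 turnovers remain, and the line must bend. I committed to complex with three exchanged leading gamma, below the doubled reading.

**Theta's shortage.** Theta's budget is 0.800, which is less than one turnover per complex. Ligand is the limiting reagent there, and at least 20.0% of the starting complex stays unexchanged. That floor names no leader, though, so my own count left theta's leader open.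

**The forecast.** It read “three equivalent sites exchanging independently”. It gave complex with three exchanged for gamma, at 74%, and complex with one exchanged for theta.

**The result.** Gamma ended with complex with three exchanged leading at 65.6%, 8.4 percentage points below the forecast. Theta ended with starting complex leading at 58.0%.

    starting complex + incoming ligand → leaving ligand + complex with one exchanged (k = 6.60 M⁻¹ h⁻¹)
    complex with one exchanged + incoming ligand → leaving ligand + complex with two exchanged (k = 18.0 M⁻¹ h⁻¹)
    complex with two exchanged + incoming ligand → leaving ligand + complex with three exchanged (k = 11.0 M⁻¹ h⁻¹)
    complex with one exchanged → decomposed reagent (k = 0.0520 h⁻¹)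
    complex with two exchanged → side product (k = 0.0290 h⁻¹)
    protic impurity + incoming ligand → quenched reagent (k = 67.0 M⁻¹ h⁻¹)

**The parting point.** The second exchange's rate constant was 2.7 times the first's. In gamma at 20.0 h, the first step still drew ligand at 0.82 of the second's rate. Gamma's budget of 3.80 closed: 2.41 turnovers had been spent and 1.39 lay unspent. The neighbour with 0.10 M of ligand has a budget of 9.80. The computed flask spent 2.90 turnovers and held 93.5% complex with three exchanged.

Readings and results stem from a simulated flask on assumed constants, noise included.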